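**Easy count.** Counting turnovers was the easy step I took first, since the east flask, followed so far and asked about at 8.0 d, had to be judged from two runs.

| flask | starting material | second substrate | free enzyme | temperature | remark | time |
|---|---|---|---|---|---|---|
| east | 0.020 M | 0.024 M | 10 µM | 5 °C | the very flask that is asked about, followed so far |  |
| south-east | 0.020 M | 0.024 M | 20 µM | 11 °C | run made earlier |  |
| flask | 0.020 M | 0.0240 M | 10 µM | 5 °C |  | 8.0 d |

- birch: at 8.0 d add free enzyme, 100 % of the amount charged, then wait 4.0 d
- ash: at 8.0 d raise the temperature by 15 K, then wait 4.0 d
- elm: at 8.0 d add second substrate, 50.0 % of the amount charged, then wait 4.0 d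
- oak: at 8.0 d take out 90 % of the target then present, then wait 4.0 d
- larch: change nothing and wait 4.0 d more

| run | time / d | target / % |
|---|---|---|
| east | 1.04 | 50 |
| east | 2.08 | 69 |
| east | 3.00 | 76 |
| east | 4.00 | 77 |
| east | 5.00 | 76 |
| south-east | 0.625 | 66 |
| south-east | 1.25 | 74 |
| south-east | 2.50 | 75 |
| south-east | 4.00 | 74 |
| south-east | 8.00 | 78 |

(readings scatter by 1.5 percentage points)

- target that was removed still counts
- additions bring no volume worth counting

- target, in percent of the starting material first charged, at 8.0 d
- which option adds most target ("none" when 2 percentage points or less is all one gets) (birch / ash / elm / oak / larch / none)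
- target present, with what was taken out counted in, in percent of the starting material first charged, after ash
- target present, with what was taken out counted in, in percent of the starting material first charged, after oak

**First estimate.** Finishing the east flask needed 2000 turnovers per enzyme charged. Its reading of 77 % at 4.00 d stood for 1540, and this turnover count, target made per free enzyme charged, became my yardstick. I supposed first that each enzyme had a set budget of about that many turnovers, which put the east flask near 77 % at 8.0 d.

**First doubt.** The south-east run spoke against a set budget. It had twice the enzyme, though it was also warmer, yet its reading of 75 % stood for 750, about half the east count. So in these two runs the target repeated itself and the count did not, which looked like a balance between the substrates and the target.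

**Second doubt.** But failing enzyme also flattens a curve. The east count first rose at 962 d⁻¹, then the readings gave 76 % at 3.00 d and 76 % at 5.00 d, with a scatter of 1.5 percentage points. The count could not tell the two kinds of stop apart. I kept the plateau for the east flask and left the kind of stop open: I expected birch to pay if the enzyme was failing, and oak if the east flask stood at a balance.

**The forecast.** It gave 76 % at 8.0 d, 75.5 % after ash and 89 % after oak, and it chose oak. Its ground: “That points to true equilibrium, not enzyme death or stalling.” It agreed with my plateau, but it chose a kind of stop where I stayed undecided.

**The flask.** The east flask gave 81.4 % at 8.0 d, 81.5 % after ash and 82.9 % after oak. The best option was birch, adding 6.3 points, while oak added 1.6 points, the same as larch at 1.6 points.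

    free enzyme → unfolded enzyme (k = 6.10 × 10⁻⁵ min⁻¹, Ea = 235 kJ mol⁻¹)
    starting material + free enzyme ⇌ first complex (K = 330 L mol⁻¹, k = 5600 L mol⁻¹ min⁻¹, Ea = 36.0 kJ mol⁻¹, ΔH = −46.0 kJ mol⁻¹)
    first complex ⇌ loaded enzyme + first product (K = 0.0100 M, k = 140 min⁻¹, Ea = 70.0 kJ mol⁻¹, ΔH = 7.00 kJ mol⁻¹)
    second substrate + loaded enzyme ⇌ second complex (K = 26.0 L mol⁻¹, k = 14000 L mol⁻¹ min⁻¹, Ea = 38.0 kJ mol⁻¹, ΔH = −21.0 kJ mol⁻¹)
    second complex → free enzyme + target (k = 3.50 min⁻¹, Ea = 83.0 kJ mol⁻¹)
    2 free enzyme → spent catalyst (k = 1200 L mol⁻¹ min⁻¹, Ea = 49.0 kJ mol⁻¹)
    (constants at 5 °C)

**What happened.** In the east flask, by 0.800 d, the step from second substrate and loaded enzyme to second complex had behind it 55 % of its turnover up to 8.0 d, while loaded enzyme stood at 34.2 % of the catalyst charged. At 8.00 d spent catalyst in the east flask stood at 91.7 % of the catalyst charged, the count at 1630 of the 2000 needed, with 19 % of the starting material still there.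

**Second flask.** A neighbour flask, like the east flask in all else, had [second substrate] = 0.096 M. Scaled in step with that charge, my yardstick gave a count of 6160, above the same need of 2000, so this reckoning pointed to starting material as the limiting reagent in the neighbour flask. Computed, the neighbour flask gave 99.0 %, a count of 1980, with 0.97 % of the starting material and 79 % of the second substrate left.

The readings were generated by integration for an exercise; noise was put on by code.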